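The target is read as catechin-(4α→8)-catechin-(4α→6)-catechin, with all three units (2R,3S) and both interflavan bonds 3,4-trans.

The route rests on disconnecting ring C of the upper catechin unit at O1–C2 and C3–C4. C4 of that ring is a diarylmethine and the adjacent A-ring carbons C4a–C8a carry O1, so O1–C8a–C4a–C4 is the retron of an o-quinone methide. A late carbinol, in which C4 already links a new phloroglucinol ring to C8 of a preformed catechin-(4α→6)-catechin dimer, is dehydrated by a chiral phosphoric acid and trapped by an α-aryl enamide: one operation closes the pyran ring, sets C4 and leaves a flav-2-ene. Hydroboration anti to the C4 aryl group then sets C2 and C3, and hydrogenolysis releases the target.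

Key step: step 11

Assumption: the sense of induction of the phosphoric acid at C4 cannot be fixed on paper for this substrate, so the (R)-acid is written and its antipode takes its place if a trial on 14 shows it to be the matched one; flavan numbering is used for every unit, α being the face of the 2-aryl group of a (2R)-flavan.

Step 1
Reactants: 1 (+)-catechin
Product: 2 5,7,3',4'-tetra-O-benzyl-(+)-catechin
Conditions: BnBr (4.4 equiv), K2CO3, DMF, 0 °C to rt
Reagents that add atoms: benzyl bromide, BrCc1ccccc1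
Why: Williamson ether synthesis in which carbonate deprotonates only the four phenols, so the secondary 3-OH stays free and C2 and C3 are untouched.

Step 2
Reactants: 2 5,7,3',4'-tetra-O-benzyl-(+)-catechin
Product: 3 8-bromo-5,7,3',4'-tetra-O-benzyl-(+)-catechin
Conditions: NBS (1.0 equiv), CH2Cl2, −78 °C to 0 °C
Reagents that add atoms: N-bromosuccinimide, O=C1CCC(=O)N1Br
Why: Electrophilic aromatic bromination goes to C8, the most reactive position of the phloroglucinol-type ring A, and the bromine later blocks C8 so that C6 is the only nucleophilic ring A position left.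

Step 3
Reactants: 2 5,7,3',4'-tetra-O-benzyl-(+)-catechin
Product: 4 8-iodo-5,7,3',4'-tetra-O-benzyl-(+)-catechin
Conditions: NIS (1.05 equiv), DMF, 0 °C to rt, dark
Reagents that add atoms: N-iodosuccinimide, O=C1CCC(=O)N1I
Why: Electrophilic aromatic iodination with the same C8 regioselectivity as the bromination; the iodine caps C8 against self-condensation in step 6 and is the handle for metalation beside the bromide in step 9.

Step 4
Reactants: 4 8-iodo-5,7,3',4'-tetra-O-benzyl-(+)-catechin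
Product: 5 4β-(2-ethoxyethoxy)-8-iodo-5,7,3',4'-tetra-O-benzylcatechin
Conditions: DDQ (2 equiv), 2-ethoxyethanol (5 equiv), CH2Cl2, rt
Reagents that add atoms: 2-ethoxyethanol, CCOCCO
Why: DDQ benzylic oxidation, in which hydride abstraction from C4 gives a cation stabilised by the ring A oxygens and the alcohol adds axially, trans to the 2-aryl group, so the new centre is 4β (it is ionised again in step 6).

Step 5
Reactants: 5 4β-(2-ethoxyethoxy)-8-iodo-5,7,3',4'-tetra-O-benzylcatechin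
Product: 6 3-O-acetyl-4β-(2-ethoxyethoxy)-8-iodo-5,7,3',4'-tetra-O-benzylcatechin
Conditions: Ac2O, DMAP (cat.), pyridine, rt
Reagents that add atoms: acetic anhydride, CC(=O)OC(C)=O
Why: DMAP-catalysed acylation of the secondary alcohol installs the participating group needed for step 6 without touching a stereocentre.

Step 6
Reactants: 6 3-O-acetyl-4β-(2-ethoxyethoxy)-8-iodo-5,7,3',4'-tetra-O-benzylcatechin; 3 8-bromo-5,7,3',4'-tetra-O-benzyl-(+)-catechin (3 equiv, excess recovered)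
Product: 7 3-O-acetyl-5,7,3',4'-tetra-O-benzyl-8-iodocatechin-(4α→6)-5,7,3',4'-tetra-O-benzyl-8-bromocatechin
Conditions: TMSOTf (0.5 equiv), CH2Cl2, −78 °C; aq NaHCO3
Reagents that add atoms: none
Why: Lewis acid-promoted Friedel–Crafts alkylation in which TMSOTf ionises the C4 ether, the 3-acetate bridges the β face of the cation (neighbouring-group participation) and C6 of 3, the only free ring A position, attacks from the α face to set the 3,4-trans (4α) centre.

Step 7
Reactants: 7 3-O-acetyl-5,7,3',4'-tetra-O-benzyl-8-iodocatechin-(4α→6)-5,7,3',4'-tetra-O-benzyl-8-bromocatechin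
Product: 9 3,5,7,3',4'-penta-O-benzyl-8-iodocatechin-(4α→6)-3,5,7,3',4'-penta-O-benzyl-8-bromocatechin, via dimer 3,3''-diol 8 (not isolated)
Conditions: powdered KOH (excess), BnBr (4 equiv), 18-crown-6 (cat.), THF, rt
Reagents that add atoms: benzyl bromide, BrCc1ccccc1
Why: One-pot saponification and Williamson benzylation removes the acetate and caps both secondary alcohols, leaving no acidic or electrophilic group for the organometallic step, while aryl halides and stereocentres are inert to hydroxide.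

Step 8
Reactants: 10 2,4,6-trihydroxybenzaldehyde
Product: 11 4,6-bis(benzyloxy)-2-hydroxybenzaldehyde
Conditions: BnBr (2.05 equiv), K2CO3, DMF, 0 °C to rt
Reagents that add atoms: benzyl bromide, BrCc1ccccc1
Why: Williamson etherification stops at the dibenzyl ether because the last ortho hydroxyl is tied up in a hydrogen bond to the formyl group and is the least nucleophilic.

Step 9
Reactants: 9 3,5,7,3',4'-penta-O-benzyl-8-iodocatechin-(4α→6)-3,5,7,3',4'-penta-O-benzyl-8-bromocatechin; 11 4,6-bis(benzyloxy)-2-hydroxybenzaldehyde (1.3 equiv)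
Product: 14 [4,6-bis(benzyloxy)-2-hydroxyphenyl](upper-unit C8 of the deca-O-benzyl catechin-(4α→6)-8-bromocatechin dimer)methanol as both carbinol epimers, via upper-unit C8 arylmagnesium chloride 12 (not isolated), via sodium 3,5-bis(benzyloxy)-2-formylphenolate 13 (not isolated)
Conditions: 9, i-PrMgCl·LiCl (1.1 equiv), THF, 0 °C to rt; separately 11, NaH (1.0 equiv), THF, 0 °C; combine, 0 °C to rt; sat. aq NH4Cl, 0 °C; used crude
Reagents that add atoms: none
Why: Iodine–magnesium exchange is far faster at the aryl iodide flanked by two oxygens than at the aryl bromide, and the arylmagnesium reagent then undergoes Grignard 1,2-addition to the formyl group of the preformed phenoxide; the new carbinol centre is uncontrolled and becomes planar in step 11.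

Step 10
Reactants: 15 3,4-bis(benzyloxy)benzonitrile
Product: 17 N-{1-[3,4-bis(benzyloxy)phenyl]ethenyl}acetamide, via bromomagnesium ketimide 16 (not isolated)
Conditions: MeMgBr (1.2 equiv), THF, 0 °C to rt; then Ac2O (1.5 equiv), 0 °C to rt
Reagents that add atoms: methylmagnesium bromide, C[Mg]Br; acetic anhydride, CC(=O)OC(C)=O
Why: Grignard addition to the nitrile gives the metallo-ketimine, and N-acetylation followed by imine–enamide tautomerisation gives the α-aryl enamide (no stereocentre).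

Step 11
Reactants: 14 [4,6-bis(benzyloxy)-2-hydroxyphenyl](upper-unit C8 of the dimer)methanol; 17 N-{1-[3,4-bis(benzyloxy)phenyl]ethenyl}acetamide (2 equiv)
Product: 20 5,7,3',4'-tetra-O-benzylflav-2-ene-(4α→8)-3,5,7,3',4'-penta-O-benzylcatechin-(4α→6)-3,5,7,3',4'-penta-O-benzyl-8-bromocatechin, via o-quinone methide 18 (not isolated), via 2-acetamidoflavan aminal 19 (not isolated)
Conditions: (R)-3,3'-bis(2,4,6-triisopropylphenyl)-1,1'-binaphthyl-2,2'-diyl hydrogen phosphate (10 mol %), 4 Å molecular sieves, toluene, 0 °C to rt; then p-TsOH·H2O (20 mol %), rt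
Reagents that add atoms: none
Why: The phosphoric acid dehydrates the o-hydroxybenzhydrol 14 to o-quinone methide 18 (O1=C8a–C4a=C4, C4 bearing C8 of the middle unit), binds its quinone oxygen by a hydrogen bond and the N–H of enamide 17 through its P=O group, so that the CH2 terminus of the enamide (future C3) adds to C4 and the phenolic O1 then closes on the N-acyliminium carbon C2, after which toluenesulfonic acid eliminates acetamide from aminal 19 to give the enol ether C2=C3. The closest known reaction type is the chiral phosphoric acid-catalysed formal oxa-[4+2] cycloaddition of in situ generated o-quinone methides with enamides, followed by acid elimination to 2-aryl-4H-chromenes. The pyran ring is closed in a stepwise [4+2] annulation: intermolecular C3–C4 bond formation, then 6-exo-trig attack of O1 on the C2=N bond. The only new stereocentre that persists, C4, is set by the catalyst, which decides the face of the methide carbon that the hydrogen-bonded enamide reaches (the (R)-acid is assumed to give the 4α-aryl epimer), while the aminal centre C2 is erased by the elimination. The step needs regioselectivity (C3 to C4, O1 to C2), secured by the polarity of the enamide, and facial selectivity at C4, secured by the two-point binding in the catalyst pocket because the stereocentres of the middle unit are too remote to decide it. An excess of the strongly nucleophilic enamide outruns Friedel–Crafts capture of the cation by the free C6 and C8 positions of the new ring A.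

Step 12
Reactants: 20 5,7,3',4'-tetra-O-benzylflav-2-ene-(4α→8)-penta-O-benzylcatechin-(4α→6)-penta-O-benzyl-8-bromocatechin
Product: 22 5,7,3',4'-tetra-O-benzylcatechin-(4α→8)-3,5,7,3',4'-penta-O-benzylcatechin-(4α→6)-3,5,7,3',4'-penta-O-benzyl-8-bromocatechin, via C3 alkylborane 21 (not isolated)
Conditions: BH3·THF (4 equiv), THF, 0 °C to rt; then 3 M NaOH, 30% H2O2, 0 °C to rt
Reagents that add atoms: hydrogen peroxide, OO
Why: Hydroboration–oxidation of the enol ether places boron on C3 and hydrogen on C2 syn from the β face, anti to the pseudo-axial C4 aryl group, and oxidation with retention gives the 3β-OH, so the C4 centre sets C2 (2-aryl α) and C3 as 2,3-trans-3,4-trans.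

Step 13
Reactants: 22 5,7,3',4'-tetra-O-benzylcatechin-(4α→8)-penta-O-benzylcatechin-(4α→6)-penta-O-benzyl-8-bromocatechin
Product: 23 catechin-(4α→8)-catechin-(4α→6)-catechin
Conditions: H2 (1 atm), Pd(OH)2/C, Et3N (1.5 equiv), THF/MeOH/H2O, rt; Sephadex LH-20
Reagents that add atoms: none
Why: Catalytic hydrogenolysis cleaves the fourteen benzyl ethers and, with triethylamine as HBr acceptor, the aryl C–Br bond, without touching the ring C–O bonds, the interflavan C–C bonds or any stereocentre.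

Compound list

1 | (+)-catechin, (2R,3S)-2-(3,4-dihydroxyphenyl)chromane-3,5,7-triol | Oc1cc(O)c2c(c1)O[C@H](c1ccc(O)c(O)c1)[C@@H](O)C2 | starting material
2 | 5,7,3',4'-tetra-O-benzyl-(+)-catechin (3-OH free) | c1ccccc1COc1cc(OCc3ccccc3)c2c(c1)O[C@H](c1ccc(OCc3ccccc3)c(OCc3ccccc3)c1)[C@@H](O)C2 | intermediate
3 | 8-bromo-5,7,3',4'-tetra-O-benzyl-(+)-catechin | c1ccccc1COc1cc(OCc3ccccc3)c2c(c1Br)O[C@H](c1ccc(OCc3ccccc3)c(OCc3ccccc3)c1)[C@@H](O)C2 | intermediate
4 | 8-iodo-5,7,3',4'-tetra-O-benzyl-(+)-catechin | c1ccccc1COc1cc(OCc3ccccc3)c2c(c1I)O[C@H](c1ccc(OCc3ccccc3)c(OCc3ccccc3)c1)[C@@H](O)C2 | intermediate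
5 | (2R,3S,4S)-4β-(2-ethoxyethoxy)-8-iodo-5,7,3',4'-tetra-O-benzylcatechin (4-O cis to 3-OH, trans to the 2-aryl group) | c1ccccc1COc1cc(OCc3ccccc3)c2c(c1I)O[C@H](c1ccc(OCc3ccccc3)c(OCc3ccccc3)c1)[C@@H](O)[C@H]2OCCOCC | intermediate
6 | 3-O-acetate of 5 | c1ccccc1COc1cc(OCc3ccccc3)c2c(c1I)O[C@H](c1ccc(OCc3ccccc3)c(OCc3ccccc3)c1)[C@@H](OC(C)=O)[C@H]2OCCOCC | intermediate
7 | 3-O-acetyl-5,7,3',4'-tetra-O-benzyl-8-iodocatechin-(4α→6)-5,7,3',4'-tetra-O-benzyl-8-bromocatechin | c1ccccc1COc1cc(OCc3ccccc3)c2c(c1I)O[C@H](c1ccc(OCc3ccccc3)c(OCc3ccccc3)c1)[C@@H](OC(C)=O)[C@@H]2c1c(OCc3ccccc3)c(Br)c2c(c1OCc3ccccc3)C[C@H](O)[C@@H](c1ccc(OCc3ccccc3)c(OCc3ccccc3)c1)O2 | intermediate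
8 | 5,7,3',4'-tetra-O-benzyl-8-iodocatechin-(4α→6)-5,7,3',4'-tetra-O-benzyl-8-bromocatechin (both 3-OH free) | c1ccccc1COc1cc(OCc3ccccc3)c2c(c1I)O[C@H](c1ccc(OCc3ccccc3)c(OCc3ccccc3)c1)[C@@H](O)[C@@H]2c1c(OCc3ccccc3)c(Br)c2c(c1OCc3ccccc3)C[C@H](O)[C@@H](c1ccc(OCc3ccccc3)c(OCc3ccccc3)c1)O2 | intermediate
9 | 3,5,7,3',4'-penta-O-benzyl-8-iodocatechin-(4α→6)-3,5,7,3',4'-penta-O-benzyl-8-bromocatechin | Ic1c(OCc3ccccc3)cc(OCc3ccccc3)c2c1O[C@H](c1ccc(OCc3ccccc3)c(OCc3ccccc3)c1)[C@@H](OCc3ccccc3)[C@@H]2c1c(OCc3ccccc3)c(Br)c2c(c1OCc3ccccc3)C[C@H](OCc3ccccc3)[C@@H](c1ccc(OCc3ccccc3)c(OCc3ccccc3)c1)O2 | intermediate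
10 | 2,4,6-trihydroxybenzaldehyde | O=Cc1c(O)cc(O)cc1O | starting material
11 | 4,6-bis(benzyloxy)-2-hydroxybenzaldehyde | O=Cc1c(O)cc(OCc2ccccc2)cc1OCc2ccccc2 | intermediate
12 | upper-unit C8 arylmagnesium chloride of the dimer (iodine of 9 replaced by MgCl) | Cl[Mg]c1c(OCc3ccccc3)cc(OCc3ccccc3)c2c1O[C@H](c1ccc(OCc3ccccc3)c(OCc3ccccc3)c1)[C@@H](OCc3ccccc3)[C@@H]2c1c(OCc3ccccc3)c(Br)c2c(c1OCc3ccccc3)C[C@H](OCc3ccccc3)[C@@H](c1ccc(OCc3ccccc3)c(OCc3ccccc3)c1)O2 | intermediate
13 | sodium 3,5-bis(benzyloxy)-2-formylphenolate | [Na+].[O-]c1cc(OCc2ccccc2)cc(OCc2ccccc2)c1C=O | intermediate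
14 | [4,6-bis(benzyloxy)-2-hydroxyphenyl](upper-unit C8 of the deca-O-benzyl catechin-(4α→6)-8-bromocatechin dimer)methanol, both carbinol epimers | Oc1cc(OCc3ccccc3)cc(OCc3ccccc3)c1C(O)c1c(OCc3ccccc3)cc(OCc3ccccc3)c2c1O[C@H](c1ccc(OCc3ccccc3)c(OCc3ccccc3)c1)[C@@H](OCc3ccccc3)[C@@H]2c1c(OCc3ccccc3)c(Br)c2c(c1OCc3ccccc3)C[C@H](OCc3ccccc3)[C@@H](c1ccc(OCc3ccccc3)c(OCc3ccccc3)c1)O2 | intermediate
15 | 3,4-bis(benzyloxy)benzonitrile | N#Cc1ccc(OCc2ccccc2)c(OCc2ccccc2)c1 | starting material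
16 | bromomagnesium salt of 1-[3,4-bis(benzyloxy)phenyl]ethan-1-imine | CC(=N[Mg]Br)c1ccc(OCc2ccccc2)c(OCc2ccccc2)c1 | intermediate
17 | N-{1-[3,4-bis(benzyloxy)phenyl]ethenyl}acetamide | CC(=O)NC(=C)c1ccc(OCc2ccccc2)c(OCc2ccccc2)c1 | intermediate
18 | o-quinone methide: 3,5-bis(benzyloxy)-6-(arylmethylidene)cyclohexa-2,4-dien-1-one, aryl = upper-unit C8 of the dimer | O=C1C=C(OCc3ccccc3)C=C(OCc3ccccc3)C1=Cc1c(OCc3ccccc3)cc(OCc3ccccc3)c2c1O[C@H](c1ccc(OCc3ccccc3)c(OCc3ccccc3)c1)[C@@H](OCc3ccccc3)[C@@H]2c1c(OCc3ccccc3)c(Br)c2c(c1OCc3ccccc3)C[C@H](OCc3ccccc3)[C@@H](c1ccc(OCc3ccccc3)c(OCc3ccccc3)c1)O2 | intermediate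
19 | 2-acetamido-5,7,3',4'-tetra-O-benzylflavan-(4α→8)-penta-O-benzylcatechin-(4α→6)-penta-O-benzyl-8-bromocatechin (N,O-aminal at C2, either configuration; C3 = CH2) | c1ccccc1COc1cc(OCc3ccccc3)c2c(c1)OC(NC(C)=O)(c1ccc(OCc3ccccc3)c(OCc3ccccc3)c1)C[C@@H]2c1c(OCc3ccccc3)cc(OCc3ccccc3)c2c1O[C@H](c1ccc(OCc3ccccc3)c(OCc3ccccc3)c1)[C@@H](OCc3ccccc3)[C@@H]2c1c(OCc3ccccc3)c(Br)c2c(c1OCc3ccccc3)C[C@H](OCc3ccccc3)[C@@H](c1ccc(OCc3ccccc3)c(OCc3ccccc3)c1)O2 | intermediate
20 | 5,7,3',4'-tetra-O-benzylflav-2-ene-(4α→8)-penta-O-benzylcatechin-(4α→6)-penta-O-benzyl-8-bromocatechin (2-aryl-4H-chromene, C4 as in the target) | c1ccccc1COc1cc(OCc3ccccc3)c2c(c1)OC(c1ccc(OCc3ccccc3)c(OCc3ccccc3)c1)=C[C@@H]2c1c(OCc3ccccc3)cc(OCc3ccccc3)c2c1O[C@H](c1ccc(OCc3ccccc3)c(OCc3ccccc3)c1)[C@@H](OCc3ccccc3)[C@@H]2c1c(OCc3ccccc3)c(Br)c2c(c1OCc3ccccc3)C[C@H](OCc3ccccc3)[C@@H](c1ccc(OCc3ccccc3)c(OCc3ccccc3)c1)O2 | intermediate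
21 | 3β-boryl (BH2) 2,3-trans-3,4-trans flavan trimer (boron in place of the upper-unit 3-OH of 22) | c1ccccc1COc1cc(OCc3ccccc3)c2c(c1)O[C@H](c1ccc(OCc3ccccc3)c(OCc3ccccc3)c1)[C@@H](B)[C@@H]2c1c(OCc3ccccc3)cc(OCc3ccccc3)c2c1O[C@H](c1ccc(OCc3ccccc3)c(OCc3ccccc3)c1)[C@@H](OCc3ccccc3)[C@@H]2c1c(OCc3ccccc3)c(Br)c2c(c1OCc3ccccc3)C[C@H](OCc3ccccc3)[C@@H](c1ccc(OCc3ccccc3)c(OCc3ccccc3)c1)O2 | intermediate
22 | 5,7,3',4'-tetra-O-benzylcatechin-(4α→8)-3,5,7,3',4'-penta-O-benzylcatechin-(4α→6)-3,5,7,3',4'-penta-O-benzyl-8-bromocatechin | c1ccccc1COc1cc(OCc3ccccc3)c2c(c1)O[C@H](c1ccc(OCc3ccccc3)c(OCc3ccccc3)c1)[C@@H](O)[C@@H]2c1c(OCc3ccccc3)cc(OCc3ccccc3)c2c1O[C@H](c1ccc(OCc3ccccc3)c(OCc3ccccc3)c1)[C@@H](OCc3ccccc3)[C@@H]2c1c(OCc3ccccc3)c(Br)c2c(c1OCc3ccccc3)C[C@H](OCc3ccccc3)[C@@H](c1ccc(OCc3ccccc3)c(OCc3ccccc3)c1)O2 | intermediate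
23 | catechin-(4α→8)-catechin-(4α→6)-catechin | Oc1cc(O)c2c(c1)O[C@H](c1ccc(O)c(O)c1)[C@@H](O)[C@@H]2c1c(O)cc(O)c2c1O[C@H](c1ccc(O)c(O)c1)[C@@H](O)[C@@H]2c1c(O)cc2c(c1O)C[C@H](O)[C@@H](c1ccc(O)c(O)c1)O2 | target

Total step count: 13. Longest linear sequence: 10 steps (1, 3, 4, 5, 6, 7, 9, 11, 12, 13).

Steps most likely to fail

1. Step 11. What may go wrong: poor facial selectivity at the methide carbon, because the catalyst pocket has to take up the bulky, doubly ortho-substituted flavan-8-yl group and override whatever bias the chiral dimer exerts; arylation of the cation by electron-rich ring positions may also compete. Fallback (auxiliary control and base-mediated generation of the same quinone methide; sets out from 9 and 11, returns at 20): 11 is treated with Boc2O, i-Pr2NEt and DMAP (cat.) to give 3,5-bis(benzyloxy)-2-formylphenyl tert-butyl carbonate F1. Separately, 3,4-bis(benzyloxy)benzoic acid and (1R,2S)-trans-2-phenylcyclohexanol are joined by Steglich esterification (DCC, DMAP) to (1R,2S)-2-phenylcyclohexyl 3,4-bis(benzyloxy)benzoate F2, and Petasis methylenation (Cp2TiMe2, toluene, 65 °C) converts it into 1-[3,4-bis(benzyloxy)phenyl]ethenyl (1R,2S)-2-phenylcyclohexyl ether F3. Arylmagnesium reagent 12, made from 9 as in step 9, is added at −78 °C to F1 in the presence of F3 (3 equiv) and the mixture is warmed. After carbonyl addition the magnesium alkoxide takes over the Boc group, tert-butyl carbonate leaves and 18 forms without acid. The chiral enol ether adds endo, one of its faces being shielded by the phenylcyclohexyl group, to give the 2-[(1R,2S)-2-phenylcyclohexyloxy]flavan ketal trimer F4 (the enantiomer of the auxiliary is fixed in a trial run). PPTS in toluene then expels the auxiliary alcohol and gives 20.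

2. Step 9. What may go wrong: sluggish carbonyl addition of the hindered arylmagnesium reagent to the electron-rich, chelated aldehyde, so that protonation or reduction of the reagent wins. Fallback (the two aryl–carbon bonds of the carbinol are made in the reverse order; sets out from 9, returns at 14): reagent 12 is quenched with DMF, an unhindered formyl donor, to give the upper-unit C8 carbaldehyde of the deca-O-benzyl catechin-(4α→6)-8-bromocatechin dimer F5. Commercial 3,5-bis(benzyloxy)phenol and EtMgBr in toluene give bromomagnesium 3,5-bis(benzyloxy)phenoxide F6, which adds through its ortho carbon to F5 within the magnesium chelate (ortho-specific hydroxyalkylation of a magnesium phenoxide) and gives 14 after neutral work-up.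

3. Step 12. What may go wrong: slow or unselective hydroboration of the crowded trisubstituted enol ether, or β-elimination of the β-oxygenated organoborane with opening of the new ring. Fallback (oxygen first, hydride second; sets out from 20, returns at 22): OsO4 (cat.) with NMO dihydroxylates C2=C3 from the β face, anti to the C4 aryl group, to give the 2-hydroxyflavan-3-ol (cyclic hemiketal) trimer F7 with the 3β-OH in place. Et3SiH and BF3·OEt2 at −78 °C then reduce the C2 oxocarbenium ion by axial hydride delivery, which leaves the 2-aryl group equatorial (2,3-trans), and give 22.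

Further compounds

F1 | step 11 | 3,5-bis(benzyloxy)-2-formylphenyl tert-butyl carbonate | CC(C)(C)OC(=O)Oc1cc(OCc2ccccc2)cc(OCc2ccccc2)c1C=O
F2 | step 11 | (1R,2S)-2-phenylcyclohexyl 3,4-bis(benzyloxy)benzoate | O=C(O[C@@H]1CCCC[C@H]1c1ccccc1)c1ccc(OCc2ccccc2)c(OCc2ccccc2)c1
F3 | step 11 | 1-[3,4-bis(benzyloxy)phenyl]ethenyl (1R,2S)-2-phenylcyclohexyl ether | C=C(O[C@@H]1CCCC[C@H]1c1ccccc1)c1ccc(OCc2ccccc2)c(OCc2ccccc2)c1
F4 | step 11 | 2-[(1R,2S)-2-phenylcyclohexyloxy]-5,7,3',4'-tetra-O-benzylflavan-(4α→8)-penta-O-benzylcatechin-(4α→6)-penta-O-benzyl-8-bromocatechin (ketal at C2, C3 = CH2) | c1ccccc1COc1cc(OCc3ccccc3)c2c(c1)OC(O[C@@H]4CCCC[C@H]4c5ccccc5)(c1ccc(OCc3ccccc3)c(OCc3ccccc3)c1)C[C@@H]2c1c(OCc3ccccc3)cc(OCc3ccccc3)c2c1O[C@H](c1ccc(OCc3ccccc3)c(OCc3ccccc3)c1)[C@@H](OCc3ccccc3)[C@@H]2c1c(OCc3ccccc3)c(Br)c2c(c1OCc3ccccc3)C[C@H](OCc3ccccc3)[C@@H](c1ccc(OCc3ccccc3)c(OCc3ccccc3)c1)O2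
F5 | step 9 | upper-unit C8 carbaldehyde of the deca-O-benzyl catechin-(4α→6)-8-bromocatechin dimer | O=Cc1c(OCc3ccccc3)cc(OCc3ccccc3)c2c1O[C@H](c1ccc(OCc3ccccc3)c(OCc3ccccc3)c1)[C@@H](OCc3ccccc3)[C@@H]2c1c(OCc3ccccc3)c(Br)c2c(c1OCc3ccccc3)C[C@H](OCc3ccccc3)[C@@H](c1ccc(OCc3ccccc3)c(OCc3ccccc3)c1)O2
F6 | step 9 | bromomagnesium 3,5-bis(benzyloxy)phenoxide | Br[Mg]Oc1cc(OCc2ccccc2)cc(OCc2ccccc2)c1
F7 | step 12 | 2-hydroxy-5,7,3',4'-tetra-O-benzylflavan-3β-ol-(4α→8)-penta-O-benzylcatechin-(4α→6)-penta-O-benzyl-8-bromocatechin (hemiketal at C2) | c1ccccc1COc1cc(OCc3ccccc3)c2c(c1)OC(O)(c1ccc(OCc3ccccc3)c(OCc3ccccc3)c1)[C@@H](O)[C@@H]2c1c(OCc3ccccc3)cc(OCc3ccccc3)c2c1O[C@H](c1ccc(OCc3ccccc3)c(OCc3ccccc3)c1)[C@@H](OCc3ccccc3)[C@@H]2c1c(OCc3ccccc3)c(Br)c2c(c1OCc3ccccc3)C[C@H](OCc3ccccc3)[C@@H](c1ccc(OCc3ccccc3)c(OCc3ccccc3)c1)O2
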